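**Retrosynthetic overview**

1. Numbering used below (labdane type): ring A = C1–C5 and C10 (C4 gem-dimethyl, C5 the ring CH, C10 the quaternary carbon with the C20 methyl); C6–C8 and C17 = the 3-oxobutyl chain; C9 = the ketone on C10; C11–C15 = the ester chain with the C13 methyl centre.
2. Late disconnections: the acetate (lipase), the glycerol ester at C15 (from (S)-solketal) and two C=C reductions lead back to a cyclohexene keto enone ester whose only ring is ring A.
3. Key disconnection: ring A is cut at C2–C3 and C5–C10 into a C2–C1–C10 bis-nucleophile and a C3–C4–C5 bis-electrophile, joined in one flask by a Wittig olefination and a palladium-catalysed allylic alkylation. The bis-nucleophile carries a phosphonium salt at C2 and a regiodefined enol silane at C10, both from iodotrimethylsilane opening of a 1-methylcyclopropyl ketone that already holds C9 and the C11–C15 chain; the bis-electrophile carries an aldehyde at C3 and an allylic carbonate at C5 that is conjugated through C6=C7 to the C8 ketone.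
4. Enabling feature: in ring A the quaternary C10 is the α-carbon of the C9 ketone and lies 1,3 to C2, while C5 is the γ-carbon of the C8 ketone (allylic once C6=C7 is present) and lies 1,3 to C3 across the non-enolisable C4 gem-dimethyl carbon; the six ring carbons thus split into a 1,3-donor triad and a 1,3-acceptor triad.
5. Stereocontrol and ring order: C5 comes from a catalytic asymmetric reverse prenylation and is carried through the palladium step with retention, C10 is set in the ring closure, C13 comes from methyl hydrogen (R)-3-methylglutarate and the glycerol centre from (S)-solketal; ring A is the only carbocycle and is formed in step 9 (the dioxolane of solketal is a protecting ring only).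

Key step: step 9

Remark: the prenyl pinacol boronate, 1-methylcyclopropane-1-carbonyl chloride, methyl hydrogen (R)-3-methylglutarate and (S)-solketal are taken as purchasable; the enol silane double bond is drawn without geometry because both isomers give the same C10 enolate.

**Route**

Step 1
Reactants: 1 2-methylfuran
Product: 2 (E)-4-oxopent-2-enal
Conditions: N-bromosuccinimide, NaHCO3, acetone/H2O 10:1, −15 °C; then pyridine (cat.), 20 °C
Reagents that add atoms: water (O)
Why: Oxidative ring opening of the furan (bromination, hydration, loss of HBr) should give the cis keto enal, which pyridine isomerises to the E isomer; no stereocentre is formed.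

Step 2
Reactants: 2 (E)-4-oxopent-2-enal; 3 4,4,5,5-tetramethyl-2-(3-methylbut-2-en-1-yl)-1,3,2-dioxaborolane
Product: 4 (3E,5R)-5-hydroxy-6,6-dimethylocta-3,7-dien-2-one
Conditions: (S)-TRIP [(S)-3,3'-bis(2,4,6-triisopropylphenyl)-1,1'-binaphthyl-2,2'-diyl hydrogen phosphate] (5 mol%), 4 Å molecular sieves, toluene, −30 °C; aqueous NaHCO3 work-up
Reagents that add atoms: none
Why: Chiral phosphoric acid-catalysed allylboration of the aldehyde (the ketone is left alone) through a closed chair transition state with allylic transposition should attach the tert-prenyl unit, the (S) catalyst being chosen to deliver it to the Si face and so set the (R) carbinol centre that becomes C5.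

Step 3
Reactants: 4 (3E,5R)-5-hydroxy-6,6-dimethylocta-3,7-dien-2-one
Product: 5 methyl (3E,5R)-6,6-dimethyl-2-oxoocta-3,7-dien-5-yl carbonate
Conditions: ClCO2Me, pyridine, DMAP (cat.), CH2Cl2, 0 °C
Reagents that add atoms: methyl chloroformate (COC(Cl)=O)
Why: O-acylation of the secondary allylic alcohol (carbonate formation) should install the leaving group for the later allylic substitution without touching the stereocentre.

Step 4
Reactants: 5 methyl (3E,5R)-6,6-dimethyl-2-oxoocta-3,7-dien-5-yl carbonate
Product: 6 (3R,4E)-2,2-dimethyl-1,6-dioxohept-4-en-3-yl methyl carbonate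
Conditions: O3, CH2Cl2, −78 °C (Sudan Red 7B end point); then Me2S, −78 → 20 °C
Reagents that add atoms: ozone ([O-][O+]=O)
Why: Chemoselective ozonolysis: the isolated monosubstituted vinyl group should react far faster than the electron-poor enone double bond, and reductive work-up gives the non-enolisable aldehyde (future C3).

Step 5
Reactants: 7 (3R)-5-methoxy-3-methyl-5-oxopentanoic acid
Product: 8 methyl (3R)-5-hydroxy-3-methylpentanoate
Conditions: BH3·SMe2, THF, 0 → 20 °C; then H2O
Reagents that add atoms: none
Why: Chemoselective borane reduction of the carboxylic acid beside the methyl ester; the future C13 centre is not involved, and the crude hydroxy ester is used at once to avoid lactonisation.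

Step 6
Reactants: 8 methyl (3R)-5-hydroxy-3-methylpentanoate
Product: 9 methyl (3S)-5-iodo-3-methylpentanoate
Conditions: I2, PPh3, imidazole, CH2Cl2, 0 °C
Reagents that add atoms: iodine (II)
Why: Appel-type iodination of the primary alcohol by SN2 displacement; the descriptor changes to S only through the priority rules.

Step 7
Reactants: 9 methyl (3S)-5-iodo-3-methylpentanoate; 10 1-methylcyclopropane-1-carbonyl chloride
Product: 12 methyl (3R)-3-methyl-6-(1-methylcyclopropyl)-6-oxohexanoate, via alkylzinc iodide 11 (not isolated)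
Conditions: Zn dust (activated), LiCl, THF, 35 °C; then 10, Pd(PPh3)4 (3 mol%), 0 → 20 °C
Reagents that add atoms: none
Why: Zinc insertion into the primary iodide tolerates the ester, and palladium-catalysed Negishi acylation of the alkylzinc iodide should give the cyclopropyl ketone that holds C9, C10, C20, C1 and C2.

Step 8
Reactants: 12 methyl (3R)-3-methyl-6-(1-methylcyclopropyl)-6-oxohexanoate
Product: 14 {(7R)-9-methoxy-3,7-dimethyl-9-oxo-4-[(trimethylsilyl)oxy]non-3-en-1-yl}triphenylphosphonium iodide, via iodo enol silane 13 (not isolated)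
Conditions: Me3SiI (1.05 equiv), CH2Cl2, 0 → 20 °C; then PPh3, MeCN, 50 °C; precipitation from dry Et2O under argon
Reagents that add atoms: iodotrimethylsilane (C[Si](C)(C)I); triphenylphosphine (c1ccc(cc1)P(c1ccccc1)c1ccccc1)
Why: Homoconjugate ring opening of the cyclopropyl ketone by iodotrimethylsilane should give, regiospecifically, the tetrasubstituted enol silane with a primary iodide at C2, and SN2 quaternisation of triphenylphosphine at that iodide gives the phosphonium salt.

Step 9
Reactants: 14 {(7R)-9-methoxy-3,7-dimethyl-9-oxo-4-[(trimethylsilyl)oxy]non-3-en-1-yl}triphenylphosphonium iodide; 6 (3R,4E)-2,2-dimethyl-1,6-dioxohept-4-en-3-yl methyl carbonate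
Product: 17 methyl (3R)-3-methyl-6-oxo-6-{(1R,6R)-1,5,5-trimethyl-6-[(1E)-3-oxobut-1-en-1-yl]cyclohex-3-en-1-yl}hexanoate, via phosphorus ylide 15 (not isolated), via Z-olefin enol silane 16 (not isolated)
Conditions: NaN(SiMe3)2 (1.0 equiv), THF, −78 °C; add 6, −78 → 0 °C; then Pd2(dba)3·CHCl3 (2.5 mol%), dppe (6 mol%), 0 → 40 °C
Reagents that add atoms: none
Why: NaN(SiMe3)2 converts 14 into ylide 15, whose Wittig reaction with the α-quaternary aldehyde of 6 should give the Z-olefin 16 (C2=C3) under salt-free kinetic control; zerovalent palladium then ionises the allylic carbonate with inversion to a C5–C6–C7 π-allyl complex, the liberated methoxide removes the silyl group, and the regiodefined C10 enolate attacks C5 anti to palladium (C5–C10). The closest known reaction types are the Z-selective Wittig olefination of non-stabilised ylides and the neutral Tsuji–Trost allylation of ketone enol silanes with allylic carbonates, here run one after the other in one flask. Ring A closes in a 6-(enolexo)-exo-trig mode, the allyl arm and the enolate C=C both staying outside the new ring, and the Z-olefin and the C4 gem-dimethyl group hold C5 and C10 close. C5 is controlled by the (R) carbonate centre through double inversion (net retention), and C10 by a half-chair transition state in which the π-allyl arm and the bulky enolate carbon C9 are pseudo-equatorial and the C20 methyl is pseudo-axial, which gives the trans relation of C6 and C9. The step needs attack at C5 and not at C7 or through oxygen, which the six- against eight-membered ring size and the acyl group on C7 (attack at the distal terminus, conjugated enone product) should secure, and it needs the Z-olefin, because the E isomer cannot close the ring. No free base builds up, so the γ-acidic C5–H of the enone should not epimerise.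

Step 10
Reactants: 17 methyl (3R)-3-methyl-6-oxo-6-{(1R,6R)-1,5,5-trimethyl-6-[(1E)-3-oxobut-1-en-1-yl]cyclohex-3-en-1-yl}hexanoate
Product: 18 methyl (3R)-3-methyl-6-oxo-6-[(1R,2R)-1,3,3-trimethyl-2-(3-oxobutyl)cyclohexyl]hexanoate
Conditions: H2 (1 atm), Pd/C (10%), EtOAc, 20 °C
Reagents that add atoms: none
Why: Heterogeneous catalytic hydrogenation should saturate the ring olefin and the enone double bond without touching the ketones, the ester or the two ring stereocentres.

Step 11
Reactants: 18 methyl (3R)-3-methyl-6-oxo-6-[(1R,2R)-1,3,3-trimethyl-2-(3-oxobutyl)cyclohexyl]hexanoate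
Product: 19 (3R)-3-methyl-6-oxo-6-[(1R,2R)-1,3,3-trimethyl-2-(3-oxobutyl)cyclohexyl]hexanoic acid
Conditions: Me3SnOH (5 equiv), ClCH2CH2Cl, 80 °C; then 1 M HCl wash
Reagents that add atoms: trimethyltin hydroxide (C[Sn](C)(C)O)
Why: Near-neutral ester cleavage with trimethyltin hydroxide (acyl–oxygen cleavage) should avoid intramolecular aldol reactions of the 1,6-diketone and any epimerisation.

Step 12
Reactants: 19 (3R)-3-methyl-6-oxo-6-[(1R,2R)-1,3,3-trimethyl-2-(3-oxobutyl)cyclohexyl]hexanoic acid; 20 [(4S)-2,2-dimethyl-1,3-dioxolan-4-yl]methanol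
Product: 21 [(4R)-2,2-dimethyl-1,3-dioxolan-4-yl]methyl (3R)-3-methyl-6-oxo-6-[(1R,2R)-1,3,3-trimethyl-2-(3-oxobutyl)cyclohexyl]hexanoate
Conditions: EDC·HCl, DMAP (cat.), CH2Cl2, 0 → 20 °C
Reagents that add atoms: none
Why: Carbodiimide/DMAP (Steglich) esterification of the primary alcohol of (S)-solketal brings in the glycerol stereocentre from the chiral pool; the descriptor changes to R only through the priority rules.

Step 13
Reactants: 21 [(4R)-2,2-dimethyl-1,3-dioxolan-4-yl]methyl (3R)-3-methyl-6-oxo-6-[(1R,2R)-1,3,3-trimethyl-2-(3-oxobutyl)cyclohexyl]hexanoate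
Product: 22 (2R)-2,3-dihydroxypropyl (3R)-3-methyl-6-oxo-6-[(1R,2R)-1,3,3-trimethyl-2-(3-oxobutyl)cyclohexyl]hexanoate
Conditions: AcOH/H2O 4:1, 40 °C; evaporation below 30 °C
Reagents that add atoms: none
Why: Mild acid-catalysed acetal hydrolysis, chosen to limit 1,2-acyl migration in the monoacylglycerol.

Step 14
Reactants: 22 (2R)-2,3-dihydroxypropyl (3R)-3-methyl-6-oxo-6-[(1R,2R)-1,3,3-trimethyl-2-(3-oxobutyl)cyclohexyl]hexanoate
Product: 23 (2R)-3-(acetyloxy)-2-hydroxypropyl (3R)-3-methyl-6-oxo-6-[(1R,2R)-1,3,3-trimethyl-2-(3-oxobutyl)cyclohexyl]hexanoate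
Conditions: vinyl acetate (3 equiv), Novozym 435 (immobilised Candida antarctica lipase B), t-BuOMe, 20 °C
Reagents that add atoms: vinyl acetate (CC(=O)OC=C)
Why: Lipase-catalysed transesterification with vinyl acetate should acylate only the primary hydroxyl group, leaving the secondary alcohol free and the stereocentre untouched.

**Compound list**

1 | 2-methylfuran | Cc1ccco1 | starting material
2 | (E)-4-oxopent-2-enal | O=C/C=C/C(C)=O | intermediate
3 | 4,4,5,5-tetramethyl-2-(3-methylbut-2-en-1-yl)-1,3,2-dioxaborolane | CC(C)=CCB1OC(C)(C)C(C)(C)O1 | starting material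
4 | (3E,5R)-5-hydroxy-6,6-dimethylocta-3,7-dien-2-one | C=CC(C)(C)[C@H](O)/C=C/C(C)=O | intermediate
5 | methyl (3E,5R)-6,6-dimethyl-2-oxoocta-3,7-dien-5-yl carbonate | C=CC(C)(C)[C@H](OC(=O)OC)/C=C/C(C)=O | intermediate
6 | (3R,4E)-2,2-dimethyl-1,6-dioxohept-4-en-3-yl methyl carbonate | O=CC(C)(C)[C@H](OC(=O)OC)/C=C/C(C)=O | intermediate
7 | (3R)-5-methoxy-3-methyl-5-oxopentanoic acid | COC(=O)C[C@H](C)CC(O)=O | starting material
8 | methyl (3R)-5-hydroxy-3-methylpentanoate | COC(=O)C[C@H](C)CCO | intermediate
9 | methyl (3S)-5-iodo-3-methylpentanoate | COC(=O)C[C@H](C)CCI | intermediate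
10 | 1-methylcyclopropane-1-carbonyl chloride | CC1(CC1)C(Cl)=O | starting material
11 | [(3S)-5-methoxy-3-methyl-5-oxopentyl](iodo)zinc | COC(=O)C[C@H](C)CC[Zn]I | intermediate
12 | methyl (3R)-3-methyl-6-(1-methylcyclopropyl)-6-oxohexanoate | COC(=O)C[C@H](C)CCC(=O)C1(C)CC1 | intermediate
13 | methyl (3R)-9-iodo-3,7-dimethyl-6-[(trimethylsilyl)oxy]non-6-enoate | COC(=O)C[C@H](C)CCC(O[Si](C)(C)C)=C(C)CCI | intermediate
14 | {(7R)-9-methoxy-3,7-dimethyl-9-oxo-4-[(trimethylsilyl)oxy]non-3-en-1-yl}triphenylphosphonium iodide | COC(=O)C[C@H](C)CCC(O[Si](C)(C)C)=C(C)CC[P+](c1ccccc1)(c1ccccc1)c1ccccc1.[I-] | intermediate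
15 | methyl (3R)-3,7-dimethyl-6-[(trimethylsilyl)oxy]-9-(triphenyl-λ5-phosphanylidene)non-6-enoate | COC(=O)C[C@H](C)CCC(O[Si](C)(C)C)=C(C)CC=P(c1ccccc1)(c1ccccc1)c1ccccc1 | intermediate
16 | methyl (3R,9Z,12R,13E)-12-[(methoxycarbonyl)oxy]-3,7,11,11-tetramethyl-15-oxo-6-[(trimethylsilyl)oxy]hexadeca-6,9,13-trienoate | COC(=O)C[C@H](C)CCC(O[Si](C)(C)C)=C(C)C/C=C\C(C)(C)[C@H](OC(=O)OC)/C=C/C(C)=O | intermediate
17 | methyl (3R)-3-methyl-6-oxo-6-{(1R,6R)-1,5,5-trimethyl-6-[(1E)-3-oxobut-1-en-1-yl]cyclohex-3-en-1-yl}hexanoate | CC(=O)/C=C/[C@@H]1C(C)(C)C=CC[C@@]1(C)C(=O)CC[C@@H](C)CC(=O)OC | intermediate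
18 | methyl (3R)-3-methyl-6-oxo-6-[(1R,2R)-1,3,3-trimethyl-2-(3-oxobutyl)cyclohexyl]hexanoate | CC(=O)CC[C@@H]1C(C)(C)CCC[C@@]1(C)C(=O)CC[C@@H](C)CC(=O)OC | intermediate
19 | (3R)-3-methyl-6-oxo-6-[(1R,2R)-1,3,3-trimethyl-2-(3-oxobutyl)cyclohexyl]hexanoic acid | CC(=O)CC[C@@H]1C(C)(C)CCC[C@@]1(C)C(=O)CC[C@@H](C)CC(=O)O | intermediate
20 | [(4S)-2,2-dimethyl-1,3-dioxolan-4-yl]methanol | OC[C@H]1COC(C)(C)O1 | starting material
21 | [(4R)-2,2-dimethyl-1,3-dioxolan-4-yl]methyl (3R)-3-methyl-6-oxo-6-[(1R,2R)-1,3,3-trimethyl-2-(3-oxobutyl)cyclohexyl]hexanoate | CC(=O)CC[C@@H]1C(C)(C)CCC[C@@]1(C)C(=O)CC[C@@H](C)CC(=O)OC[C@H]1COC(C)(C)O1 | intermediate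
22 | (2R)-2,3-dihydroxypropyl (3R)-3-methyl-6-oxo-6-[(1R,2R)-1,3,3-trimethyl-2-(3-oxobutyl)cyclohexyl]hexanoate | CC(=O)CC[C@@H]1C(C)(C)CCC[C@@]1(C)C(=O)CC[C@@H](C)CC(=O)OC[C@H](O)CO | intermediate
23 | (2R)-3-(acetyloxy)-2-hydroxypropyl (3R)-3-methyl-6-oxo-6-[(1R,2R)-1,3,3-trimethyl-2-(3-oxobutyl)cyclohexyl]hexanoate | CC(=O)CC[C@@H]1C(C)(C)CCC[C@@]1(C)C(=O)CC[C@@H](C)CC(=O)OC[C@H](O)COC(C)=O | target

**Step count and risks**

Total step count: 14. Longest linear sequence: 10 steps (steps 5–14; steps 1–4 followed by 9–14 are equally long).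

The three steps most likely to fail:

Step 9. The ring closure may show poor facial discrimination at the C10 enolate (cis instead of trans relation of C6 and C9). It may also go through the other allyl terminus or through oxygen, lose the C5 configuration by exchange of the allyl–palladium complex, or stall because too much E-olefin forms in the Wittig stage. The fallback separates the two bond formations and closes ring A by ring-closing metathesis. It sets out from 9 (through the zinc reagent 11) and from 5 and comes back to the route at 17. Acylation of 11 with methacryloyl chloride under Pd(PPh3)4 catalysis should give the enone methyl (3R)-3,7-dimethyl-6-oxooct-7-enoate F1. Conjugate addition of lithium divinylcuprate (CH2=CH)2CuLi to F1 should give, regiospecifically, the lithium enolate lithium (3R)-1-methoxy-3,7-dimethyl-1-oxodeca-6,9-dien-6-olate F2. Allylation of F2 in the same flask with carbonate 5 and Pd(PPh3)4 should then give the diene methyl (3R,7R,8R,9E)-3,7-dimethyl-8-(2-methylbut-3-en-2-yl)-6,11-dioxo-7-(prop-2-en-1-yl)dodec-9-enoate F3, from which any C10 epimer would be separated. Ring-closing metathesis of the allyl and vinyl groups of F3 with the second-generation Grubbs catalyst (H2IMes)(PCy3)Cl2Ru=CHPh in CH2Cl2 at 40 °C should give 17; the electron-poor enone double bond is expected to stay out of the metathesis.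

Step 8. The silyl enol ether may be lost by hydrolysis, or the iodo enol silane may close back to the cyclopropane while the phosphonium salt is formed. The fallback carries the free ketone through the Wittig step and forms the enolate only afterwards. It sets out from 12 and comes back at 17. Ring opening with Me3SiI followed by aqueous work-up should give methyl (3R,7RS)-9-iodo-3,7-dimethyl-6-oxononanoate F4, and PPh3 in MeCN should convert it into [(3RS,7R)-9-methoxy-3,7-dimethyl-4,9-dioxononyl]triphenylphosphonium iodide F5. NaN(SiMe3)2 should give the ylide methyl (3R,7RS)-3,7-dimethyl-6-oxo-9-(triphenyl-λ5-phosphanylidene)nonanoate F6, whose Wittig reaction with 6 at −78 °C should give the keto carbonate methyl (3R,7RS,9Z,12R,13E)-12-[(methoxycarbonyl)oxy]-3,7,11,11-tetramethyl-6,15-dioxohexadeca-9,13-dienoate F7, which is isolated. Cyclisation of F7 with Pd(PPh3)4 under equilibrating enolisation (KOt-Bu, t-BuOH/THF) should lead to 17, because only the C10 enolate can close a six-membered ring.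

Step 2. The γ,γ-disubstituted allylboronate may react slowly or with insufficient enantioselectivity, and the reactive keto enal may polymerise under acid catalysis. The fallback replaces the boron-based addition by a chromium-mediated one. It sets out from 2 and comes back at 4. A catalytic enantioselective Nozaki–Hiyama–Kishi prenylation with 1-bromo-3-methylbut-2-ene should give the silyl ether (3E,5R)-6,6-dimethyl-5-[(trimethylsilyl)oxy]octa-3,7-dien-2-one F8; the conditions are divalent chromium chloride CrCl2 (10 mol%), Mn powder, Me3SiCl and a chiral bis(oxazolinyl)carbazole ligand in THF. Desilylation with dilute HCl in THF should then give 4.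

**Further compounds**

F1 | step 9 | methyl (3R)-3,7-dimethyl-6-oxooct-7-enoate | COC(=O)C[C@H](C)CCC(=O)C(C)=C
F2 | step 9 | lithium (3R)-1-methoxy-3,7-dimethyl-1-oxodeca-6,9-dien-6-olate | COC(=O)C[C@H](C)CCC([O-])=C(C)CC=C.[Li+]
F3 | step 9 | methyl (3R,7R,8R,9E)-3,7-dimethyl-8-(2-methylbut-3-en-2-yl)-6,11-dioxo-7-(prop-2-en-1-yl)dodec-9-enoate | CC(=O)/C=C/[C@H](C(C)(C)C=C)[C@@](C)(CC=C)C(=O)CC[C@@H](C)CC(=O)OC
F4 | step 8 | methyl (3R,7RS)-9-iodo-3,7-dimethyl-6-oxononanoate | COC(=O)C[C@H](C)CCC(=O)C(C)CCI
F5 | step 8 | [(3RS,7R)-9-methoxy-3,7-dimethyl-4,9-dioxononyl]triphenylphosphonium iodide | COC(=O)C[C@H](C)CCC(=O)C(C)CC[P+](c1ccccc1)(c1ccccc1)c1ccccc1.[I-]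
F6 | step 8 | methyl (3R,7RS)-3,7-dimethyl-6-oxo-9-(triphenyl-λ5-phosphanylidene)nonanoate | COC(=O)C[C@H](C)CCC(=O)C(C)CC=P(c1ccccc1)(c1ccccc1)c1ccccc1
F7 | step 8 | methyl (3R,7RS,9Z,12R,13E)-12-[(methoxycarbonyl)oxy]-3,7,11,11-tetramethyl-6,15-dioxohexadeca-9,13-dienoate | COC(=O)C[C@H](C)CCC(=O)C(C)C/C=C\C(C)(C)[C@H](OC(=O)OC)/C=C/C(C)=O
F8 | step 2 | (3E,5R)-6,6-dimethyl-5-[(trimethylsilyl)oxy]octa-3,7-dien-2-one | C=CC(C)(C)[C@H](O[Si](C)(C)C)/C=C/C(C)=O
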